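**Retrosynthetic overview**

1. Target 17 ⇐ 16 (phenol desilylation) ⇐ 15 (E→Z equilibration of the C8=C9 alkene) ⇐ 13 + 14, where an Evans–Tishchenko reduction sets the C3 carbinol anti to the C1 oxygen and puts the aroyl group on C1–O.
2. 13 ⇐ 12 ⇐ 9: anionic oxy-Cope ([3,3]) ring expansion of a cyclohexene to a cyclodeca-2,6-dienone. It forms the C8–C9 bond, keeps the enone alkene ring-cis and relays the limonene stereocentre to C9, then C10.
3. 9 ⇐ (S)-isopiperitenone 2 (from (R)-limonene 1) + vinyllithium 8 (from 3-methylbutanal 3 via bromo enol ether 7).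
4. Ring order: the six-membered ring is bought in limonene; the ten-membered ring is the only ring formed (step 5).

Assumption: the target is taken exactly as written in the SMILES, i.e. (1R,2R,3R) with both ring alkenes Z (4Z,8Z, each with its two ring bonds cis).

**Route**

Step 1
Reactants: 1 (R)-(+)-limonene
Product: 2 (S)-isopiperitenone [(6S)-3-methyl-6-(prop-1-en-2-yl)cyclohex-2-en-1-one]
Conditions: CrO3 (5 mol %), t-BuOOH (70 % aq., 4 equiv), CH2Cl2, 20 °C; chromatography
Reagents that add atoms: tert-butyl hydroperoxide, CC(C)(C)OO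
Why: Chromium-catalysed allylic C–H oxidation converts the ring CH2 lying between the alkene CH and the stereocentre into the enone carbonyl (carvone, from the other allylic CH2, is removed by chromatography); the stereocentre is not touched, so (R)-1 gives (S)-2 only through a change of CIP priorities.

Step 2
Reactants: 3 3-methylbutanal
Product: 5 1-(methoxymethoxy)-3-methylbut-1-ene (E/Z mixture), via potassium enolate 4 (not isolated)
Conditions: KN(SiMe3)2, THF, −78 °C (slow addition of 3); then MeOCH2Cl, DMPU, −78 → 0 °C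
Reagents that add atoms: chloromethyl methyl ether, COCCl
Why: Kinetic deprotonation gives the potassium enolate, which the hard SN1-like electrophile MeOCH2Cl alkylates on oxygen (enolate O-alkylation); the E/Z ratio of 5 does not matter because step 3 erases it.

Step 3
Reactants: 5 1-(methoxymethoxy)-3-methylbut-1-ene
Product: 7 (1Z)-2-bromo-1-(methoxymethoxy)-3-methylbut-1-ene, via dibromo ether 6 (not isolated)
Conditions: Br2, CH2Cl2, −78 °C; then i-Pr2NEt, −78 → 40 °C; distillation
Reagents that add atoms: bromine, BrBr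
Why: Bromine adds across the electron-rich enol ether and the amine then removes HBr from the labile alpha-bromo ether through its oxocarbenium ion (bromination–dehydrobromination), which leaves Br on the isopropyl-bearing carbon, mainly as the Z isomer (Br cis to O, isopropyl trans to O) that is purified by distillation.

Step 4
Reactants: 7 (1Z)-2-bromo-1-(methoxymethoxy)-3-methylbut-1-ene; 2 (S)-isopiperitenone
Product: 9 (1S,6S)-1-[(1Z)-1-(methoxymethoxy)-3-methylbut-1-en-2-yl]-3-methyl-6-(prop-1-en-2-yl)cyclohex-2-en-1-ol, via vinyllithium 8 (not isolated)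
Conditions: 7 (1.4 equiv), t-BuLi (2.8 equiv), Et2O, −78 °C; then 2, THF, −78 °C; aq. NH4Cl
Reagents that add atoms: none
Why: Br/Li exchange proceeds with retention to the O-chelated vinyllithium, which adds 1,2 to the enone carbonyl from the face opposite the neighbouring isopropenyl group (substrate-controlled carbonyl addition), so the carbinol centre is S and the two alkenyl groups are trans.

Step 5
Reactants: 9 (1S,6S)-1-[(1Z)-1-(methoxymethoxy)-3-methylbut-1-en-2-yl]-3-methyl-6-(prop-1-en-2-yl)cyclohex-2-en-1-ol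
Product: 12 (2Z,6E,9R,10S)-9-(methoxymethoxy)-3,7-dimethyl-10-(propan-2-yl)cyclodeca-2,6-dien-1-one, via potassium alkoxide 10 (not isolated), via potassium enolate 11 (not isolated)
Conditions: KN(SiMe3)2 (1.1 equiv), THF, 0 → 25 °C; then AcOH, −78 °C
Reagents that add atoms: none
Why: Anionic oxy-Cope [3,3]-sigmatropic rearrangement through the single chair open to a trans-1,2-dialkenyl alkoxide (both ring bonds equatorial, Z-enol-ether oxygen axial) breaks the carbinol C–CH(isopropenyl) bond and forms the C8–C9 bond, so the cyclohexene alkene survives as the ring-cis 2Z enone, the new alkene is 6E, the stereocentre of 2 is relayed to 9R, and acetic acid protonates the planar-chiral enolate from its outer face to give 10S.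

Step 6
Reactants: 12 (2Z,6E,9R,10S)-9-(methoxymethoxy)-3,7-dimethyl-10-(propan-2-yl)cyclodeca-2,6-dien-1-one
Product: 13 (2Z,6E,9R,10S)-9-hydroxy-3,7-dimethyl-10-(propan-2-yl)cyclodeca-2,6-dien-1-one
Conditions: Me2BBr, CH2Cl2, −78 °C; then THF/aq. NaHCO3
Reagents that add atoms: none
Why: Me2BBr cleaves the methoxymethyl acetal at −78 °C (Lewis-acid acetal cleavage) without epimerising C10, eliminating the beta-oxygen or touching the diene.

Step 7
Reactants: 13 (2Z,6E,9R,10S)-9-hydroxy-3,7-dimethyl-10-(propan-2-yl)cyclodeca-2,6-dien-1-one; 14 4-[(tert-butyldimethylsilyl)oxy]benzaldehyde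
Product: 15 (1R,2R,3R,4Z,8E)-3-hydroxy-5,9-dimethyl-2-(propan-2-yl)cyclodeca-4,8-dien-1-yl 4-[(tert-butyldimethylsilyl)oxy]benzoate
Conditions: 14 (5 equiv), SmI2 (0.3 equiv), THF, −10 °C, dark
Reagents that add atoms: none
Why: Evans–Tishchenko reduction: the samarium-bound hemiacetal formed from the C9 hydroxyl and 14 delivers its hydride intramolecularly to the ketone, which gives the 1,3-anti diol monoester with the aroyl group on the original hydroxyl oxygen (C1 of the product) and the new 3R carbinol free.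

Step 8
Reactants: 15 (1R,2R,3R,4Z,8E)-3-hydroxy-5,9-dimethyl-2-(propan-2-yl)cyclodeca-4,8-dien-1-yl 4-[(tert-butyldimethylsilyl)oxy]benzoate
Product: 16 (1R,2R,3R,4Z,8Z)-3-hydroxy-5,9-dimethyl-2-(propan-2-yl)cyclodeca-4,8-dien-1-yl 4-[(tert-butyldimethylsilyl)oxy]benzoate
Conditions: PhSSPh (0.2 equiv), hν (350 nm, Pyrex), degassed C6H6, 20 °C
Reagents that add atoms: none
Why: Reversible addition and loss of the phenylthiyl radical (thiyl-radical alkene isomerisation) equilibrates the strained ring-trans C8=C9 bond to the ring-cis isomer, the thermodynamic minimum of a cyclodeca-1,5-diene, while the stereocentres and the 4Z alkene stay as they are.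

Step 9
Reactants: 16 (1R,2R,3R,4Z,8Z)-3-hydroxy-5,9-dimethyl-2-(propan-2-yl)cyclodeca-4,8-dien-1-yl 4-[(tert-butyldimethylsilyl)oxy]benzoate
Product: 17 (1R,2R,3R,4Z,8Z)-3-hydroxy-5,9-dimethyl-2-(propan-2-yl)cyclodeca-4,8-dien-1-yl 4-hydroxybenzoate
Conditions: Bu4NF, AcOH, THF, 0 °C
Reagents that add atoms: none
Why: Fluoride cleaves the aryl silyl ether (desilylation) and the acetic acid buffer keeps the benzoate from migrating to the neighbouring hydroxyl or hydrolysing, so the stereocentres and alkenes are unchanged.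

**Compound list**

1 | (R)-(+)-limonene [(4R)-1-methyl-4-(prop-1-en-2-yl)cyclohex-1-ene] | CC1=CC[C@@H](CC1)C(C)=C | starting material
2 | (S)-isopiperitenone [(6S)-3-methyl-6-(prop-1-en-2-yl)cyclohex-2-en-1-one] | CC1=CC(=O)[C@@H](CC1)C(C)=C | intermediate
3 | 3-methylbutanal (isovaleraldehyde) | CC(C)CC=O | starting material
4 | potassium 3-methylbut-1-en-1-olate (E/Z mixture, not isolated) | CC(C)C=C[O-].[K+] | intermediate
5 | 1-(methoxymethoxy)-3-methylbut-1-ene (E/Z mixture) | COCOC=CC(C)C | intermediate
6 | 1,2-dibromo-1-(methoxymethoxy)-3-methylbutane (diastereomer mixture, not isolated) | COCOC(Br)C(Br)C(C)C | intermediate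
7 | (1Z)-2-bromo-1-(methoxymethoxy)-3-methylbut-1-ene | COCO/C=C(\Br)C(C)C | intermediate
8 | [(1E)-1-(methoxymethoxy)-3-methylbut-1-en-2-yl]lithium (Li cis to the ether oxygen, not isolated) | COCO/C=C(\[Li])C(C)C | intermediate
9 | (1S,6S)-1-[(1Z)-1-(methoxymethoxy)-3-methylbut-1-en-2-yl]-3-methyl-6-(prop-1-en-2-yl)cyclohex-2-en-1-ol | O[C@@]1(/C(C(C)C)=C\OCOC)C=C(C)CC[C@H]1C(C)=C | intermediate
10 | potassium (1S,6S)-1-[(1Z)-1-(methoxymethoxy)-3-methylbut-1-en-2-yl]-3-methyl-6-(prop-1-en-2-yl)cyclohex-2-en-1-olate (not isolated) | [K+].[O-][C@@]1(/C(C(C)C)=C\OCOC)C=C(C)CC[C@H]1C(C)=C | intermediate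
11 | potassium (1(10)Z,2Z,6E,9R)-9-(methoxymethoxy)-3,7-dimethyl-10-(propan-2-yl)cyclodeca-1(10),2,6-trien-1-olate (not isolated) | [K+].C1/C(C)=C/CC/C(C)=C\C(\[O-])=C(C(C)C)\[C@@H]1OCOC | intermediate
12 | (2Z,6E,9R,10S)-9-(methoxymethoxy)-3,7-dimethyl-10-(propan-2-yl)cyclodeca-2,6-dien-1-one | C/C1=C/C(=O)[C@@H](C(C)C)[C@H](OCOC)C/C(C)=C/CC1 | intermediate
13 | (2Z,6E,9R,10S)-9-hydroxy-3,7-dimethyl-10-(propan-2-yl)cyclodeca-2,6-dien-1-one | C/C1=C/C(=O)[C@@H](C(C)C)[C@H](O)C/C(C)=C/CC1 | intermediate
14 | 4-[(tert-butyldimethylsilyl)oxy]benzaldehyde | CC(C)(C)[Si](C)(C)Oc1ccc(C=O)cc1 | starting material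
15 | (1R,2R,3R,4Z,8E)-3-hydroxy-5,9-dimethyl-2-(propan-2-yl)cyclodeca-4,8-dien-1-yl 4-[(tert-butyldimethylsilyl)oxy]benzoate | C/C1=C/[C@@H](O)[C@@H](C(C)C)[C@H](OC(=O)c2ccc(O[Si](C)(C)C(C)(C)C)cc2)C/C(C)=C/CC1 | intermediate
16 | (1R,2R,3R,4Z,8Z)-3-hydroxy-5,9-dimethyl-2-(propan-2-yl)cyclodeca-4,8-dien-1-yl 4-[(tert-butyldimethylsilyl)oxy]benzoate | C/C1=C/[C@@H](O)[C@@H](C(C)C)[C@H](OC(=O)c2ccc(O[Si](C)(C)C(C)(C)C)cc2)C/C(C)=C\CC1 | intermediate
17 | (1R,2R,3R,4Z,8Z)-3-hydroxy-5,9-dimethyl-2-(propan-2-yl)cyclodeca-4,8-dien-1-yl 4-hydroxybenzoate | C/C1=C/[C@@H](O)[C@@H](C(C)C)[C@H](OC(=O)c2ccc(O)cc2)C/C(C)=C\CC1 | target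

**Step count and risks**

Total steps: 9. Longest linear sequence: 8 steps (3 → 17, steps 2 to 9); the limonene branch adds one step before the two branches meet in step 4.

The three steps most likely to fail:

Step 5 (oxy-Cope). The free enolate 11 carries a beta-methoxymethoxy group and can expel it (E1cB), and the Z enol ether must place its oxygen axial in the chair, which slows the rearrangement. The fallback sets out from 9 and drops the base: the divalent palladium complex PdCl2(PhCN)2 (10 mol %, THF, 20 °C) catalyses the same oxy-Cope through a palladium-bound cyclohexyl cation, stabilised at the methyl-bearing carbon of the isopropenyl group. That cation fragments along the same chair to the neutral enol (1(10)Z,2Z,6E,9R)-9-(methoxymethoxy)-3,7-dimethyl-10-(propan-2-yl)cyclodeca-1(10),2,6-trien-1-ol F1. This enol tautomerises by outer-face protonation, so the fallback comes back to the route at 12 without an enolate ever being present.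

Step 7 (Evans–Tishchenko). The strained beta-hydroxy ketone may open by retro-aldol on the samarium alkoxide, and hydride transfer from an electron-rich aryl hemiacetal to a conjugated ketone may be slow. The fallback sets out from 13 and separates acylation from reduction. The C9 hydroxyl is esterified with 4-[(tert-butyldimethylsilyl)oxy]benzoic acid (DCC, DMAP, CH2Cl2, 0 °C) to give (1R,2S,4Z,8E)-5,9-dimethyl-3-oxo-2-(propan-2-yl)cyclodeca-4,8-dien-1-yl 4-[(tert-butyldimethylsilyl)oxy]benzoate F2. The enone carbonyl is then reduced 1,2 under Luche conditions (NaBH4, CeCl3·7H2O, MeOH, −78 °C), with hydride arriving on the outer face of the ring. The 3R alcohol comes back to the route at 15; any 3S epimer is separated and returned to F2 with MnO2. Stereocontrol here rests on ring conformation and is less assured than in the main step.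

Step 8 (E→Z equilibration). The carbon radical formed after thiyl addition could cyclise across the ring onto the 4Z alkene, equilibration may stall, and the E,Z-1,5-diene can undergo Cope rearrangement if warmed. The fallback sets out from 15 and avoids radicals. The silyl ether is removed first (Bu4NF, AcOH, THF, 0 °C) to give the 8E isomer of the target, (1R,2R,3R,4Z,8E)-3-hydroxy-5,9-dimethyl-2-(propan-2-yl)cyclodeca-4,8-dien-1-yl 4-hydroxybenzoate F3. F3 is then irradiated at 254 nm in pentane/Et2O, where the 4-hydroxybenzoate acts as a built-in sensitiser and drains the strained ring-trans alkene into the ring-cis one. This comes back to the route at 17.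

Further compounds
F1 | step 5 | (1(10)Z,2Z,6E,9R)-9-(methoxymethoxy)-3,7-dimethyl-10-(propan-2-yl)cyclodeca-1(10),2,6-trien-1-ol | C1/C(C)=C/CC/C(C)=C\C(\O)=C(C(C)C)\[C@@H]1OCOC
F2 | step 7 | (1R,2S,4Z,8E)-5,9-dimethyl-3-oxo-2-(propan-2-yl)cyclodeca-4,8-dien-1-yl 4-[(tert-butyldimethylsilyl)oxy]benzoate | C/C1=C/C(=O)[C@@H](C(C)C)[C@H](OC(=O)c2ccc(O[Si](C)(C)C(C)(C)C)cc2)C/C(C)=C/CC1
F3 | step 8 | (1R,2R,3R,4Z,8E)-3-hydroxy-5,9-dimethyl-2-(propan-2-yl)cyclodeca-4,8-dien-1-yl 4-hydroxybenzoate | C/C1=C/[C@@H](O)[C@@H](C(C)C)[C@H](OC(=O)c2ccc(O)cc2)C/C(C)=C/CC1
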